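**Retrosynthetic overview**
- The azepine ring and the fused butenolide (N,O-acetal carbon C5) are made together in the last operation: singlet-oxygen dearomatisation/decarboxylation of a 3,4-disubstituted 2-furoic acid, whose 5-hydroxybutenolide is captured by the pyrrolidine N–H (N–C5 bond).
- The furoate is attached at C6–C7 by nickel reductive cross-coupling of a primary bromide with a 4-bromofuroate made from 3-methyl-2-furoic acid.
- The appended lactone (C3–C17) comes from decarboxylative N-acyliminium formation at C3 and vinylogous Mannich addition of 3-methyl-2-silyloxyfuran, then hydrogenation.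
- The spirolactone (C9–C9a, quaternary C9) comes from vinylogous Mannich addition of a 5-(2-bromoethyl)-2-silyloxyfuran to the L-pyroglutamate-derived N-acyliminium ion, then carbamate-directed hydrogenation.
- Ring order: pyrrolidine (chiral pool) → spirolactone → appended lactone → furan attached → butenolide and azepine last.

Core atoms are labelled as in a pyrrolo[1,2-a]azepine (N4, C5, C6, C9 spiro, C9a, C3).

Assumption: the C5 N,O-acetal configuration of the target is the thermodynamic one, since it is formed under equilibrating conditions in the last step.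

**Route**

Step 1
Reactants: 1 3-methylfuran-2(5H)-one
Product: 2 3-methyl-2-(triisopropylsilyloxy)furan
Conditions: TIPSOTf (1.05 equiv), Et3N (1.3 equiv), CH2Cl2, 0 °C → rt
Reagents that add atoms: triisopropylsilyl trifluoromethanesulfonate, CC(C)[Si](C(C)C)(C(C)C)OS(=O)(=O)C(F)(F)F
Why: Soft enolisation and O-silylation of the butenolide (silyl dienol ether formation) gives the aromatic 2-silyloxyfuran; no stereocentre.

Step 2
Reactants: 2 3-methyl-2-(triisopropylsilyloxy)furan
Product: 4 5-(2-bromoethyl)-3-methyl-2-(triisopropylsilyloxy)furan, via 5-lithio-3-methyl-2-(triisopropylsilyloxy)furan 3 (not isolated)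
Conditions: s-BuLi (1.1 equiv), THF, −78 → 0 °C; then BrCH2CH2OTf (1.5 equiv), −78 °C
Reagents that add atoms: 2-bromoethyl trifluoromethanesulfonate, BrCCOS(=O)(=O)C(F)(F)F
Why: α-Lithiation of the furan C5–H followed by SN2 alkylation at the triflate carbon, which reacts far faster than C–Br; amine additives are left out so nothing competes for the triflate.

Step 3
Reactants: 5 methyl (2S)-1-(tert-butoxycarbonyl)-5-oxopyrrolidine-2-carboxylate (methyl N-Boc-L-pyroglutamate)
Product: 7 methyl (2S)-1-(tert-butoxycarbonyl)-5-methoxypyrrolidine-2-carboxylate (C5 epimers), via hemiaminal 6 (not isolated)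
Conditions: LiBHEt3 (1.1 equiv), THF, −78 °C; then AcOH (1.1 equiv), MeOH, PPTS (10 mol %), rt
Reagents that add atoms: methanol, CO
Why: Chemoselective hydride reduction of the Boc-activated (imide-like) lactam carbonyl, then acid-catalysed N,O-acetal exchange; C2 (S) is untouched and C5 becomes the iminium carbon.

Step 4
Reactants: 4 5-(2-bromoethyl)-3-methyl-2-(triisopropylsilyloxy)furan; 7 methyl (2S)-1-(tert-butoxycarbonyl)-5-methoxypyrrolidine-2-carboxylate
Product: 8 methyl (2S,5S)-1-(tert-butoxycarbonyl)-5-[(2S)-2-(2-bromoethyl)-4-methyl-5-oxo-2,5-dihydrofuran-2-yl]pyrrolidine-2-carboxylate (2,5-trans, threo)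
Conditions: TIPSOTf (10 mol %), CH2Cl2, 0 °C
Reagents that add atoms: none
Why: Vinylogous Mannich (Mukaiyama-type) reaction: furan C5 adds to the N-acyliminium ion anti to the pseudoaxial CO2Me (2,5-trans) through the open transition state that gives the threo C9/C9a adduct, as known for the 4-bromobutyl homologue; this sets C9a (S) and quaternary C9.

Step 5
Reactants: 8 (butenolide from step 4)
Product: 9 methyl (2S,5S)-1-(tert-butoxycarbonyl)-5-[(2R,4R)-2-(2-bromoethyl)-4-methyl-5-oxooxolan-2-yl]pyrrolidine-2-carboxylate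
Conditions: [Ir(cod)(PCy3)(py)]PF6 (10 mol %), H2 (1–4 atm), CH2Cl2, rt
Reagents that add atoms: none
Why: Carbamate-directed homogeneous hydrogenation (Crabtree catalyst): iridium bound to the Boc carbonyl can only reach the butenolide face that carries C9a, so hydrogen is delivered there and the methyl ends trans to C9a and cis to the bromoethyl arm.

Step 6
Reactants: 9 (saturated spirolactone methyl ester)
Product: 11 (2S,5S)-1-(tert-butoxycarbonyl)-5-[(2R,4R)-2-(2-bromoethyl)-4-methyl-5-oxooxolan-2-yl]pyrrolidine-2-carboxylic acid, via open dilithium salt 10 (not isolated)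
Conditions: LiOH (3 equiv), THF/H2O, 0 °C; then 1 M HCl to pH 2, rt
Reagents that add atoms: lithium hydroxide, [Li+].[OH-]
Why: Saponification of the methyl ester; the γ-lactone opens and re-closes on acidification (Thorpe–Ingold-assisted), the α-methyl centre is not enolised as a carboxylate, and the C2 centre is removed in the next step.

Step 7
Reactants: 11 (carboxylic acid from step 6); 2 3-methyl-2-(triisopropylsilyloxy)furan
Product: 13 tert-butyl (2S,5S)-2-[(2R,4R)-2-(2-bromoethyl)-4-methyl-5-oxooxolan-2-yl]-5-[(2S)-4-methyl-5-oxo-2,5-dihydrofuran-2-yl]pyrrolidine-1-carboxylate, via acetoxy aminal 12 (not isolated)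
Conditions: PhI(OAc)2 (1.5 equiv), I2 (0.5 equiv), CH2Cl2, visible light, rt; evaporate; then 2 (3 equiv), TIPSOTf (10 mol %), CH2Cl2, −78 → 0 °C
Reagents that add atoms: none
Why: Radical decarboxylation–oxidation (hypoiodite fragmentation) gives the α-acetoxy carbamate, whose N-acyliminium ion undergoes a second vinylogous Mannich reaction; the bulky C9a substituent is pseudoaxial (A1,3 strain with Boc) so the furan adds trans to it (C3 S), threo as before (C17 S).

Step 8
Reactants: 13 (butenolide from step 7)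
Product: 14 tert-butyl (2S,5S)-2-[(2R,4R)-2-(2-bromoethyl)-4-methyl-5-oxooxolan-2-yl]-5-[(2S,4S)-4-methyl-5-oxooxolan-2-yl]pyrrolidine-1-carboxylate
Conditions: H2 (1 atm), 5% Rh/C, EtOAc, rt
Reagents that add atoms: none
Why: Heterogeneous hydrogenation from the butenolide face opposite the pyrrolidine substituent gives the cis-2,4-disubstituted lactone (C19 S); Rh/C leaves the C–Br bond intact.

Step 9
Reactants: 15 3-methylfuran-2-carboxylic acid
Product: 16 4,5-dibromo-3-methylfuran-2-carboxylic acid
Conditions: Br2 (2.5 equiv), CHCl3, 50 °C, dark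
Reagents that add atoms: bromine, BrBr
Why: Electrophilic aromatic bromination at both free ring positions (C5 first, then C4).

Step 10
Reactants: 16 4,5-dibromo-3-methylfuran-2-carboxylic acid
Product: 17 4-bromo-3-methylfuran-2-carboxylic acid
Conditions: Zn dust (1.5 equiv), conc. aq NH3, 0 °C → rt
Reagents that add atoms: none
Why: Selective reductive removal of the α-bromine (C5) by zinc, the standard route from 4,5-dibromo- to 4-bromo-2-furoic acids.

Step 11
Reactants: 17 4-bromo-3-methylfuran-2-carboxylic acid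
Product: 18 tert-butyl 4-bromo-3-methylfuran-2-carboxylate
Conditions: isobutylene (excess), H2SO4 (cat.), CH2Cl2, rt, sealed tube
Reagents that add atoms: 2-methylpropene, CC(C)=C
Why: Acid-catalysed addition of the acid to isobutylene (tert-butyl ester formation), so that ester and Boc are cleaved together in the last step.

Step 12
Reactants: 14 (bromide from step 8); 18 tert-butyl 4-bromo-3-methylfuran-2-carboxylate
Product: 19 tert-butyl (2S,5S)-2-[(2S,4R)-2-{2-[5-(tert-butoxycarbonyl)-4-methylfuran-3-yl]ethyl}-4-methyl-5-oxooxolan-2-yl]-5-[(2S,4S)-4-methyl-5-oxooxolan-2-yl]pyrrolidine-1-carboxylate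
Conditions: NiI2·xH2O (10 mol %), 4,4′-dimethoxy-2,2′-bipyridine (10 mol %), NaI (25 mol %), pyridine (10 mol %), Zn (2 equiv), DMPU, 60 °C
Reagents that add atoms: none
Why: Nickel-catalysed reductive cross-electrophile coupling of the primary alkyl bromide with the heteroaryl bromide forms C6–C7; lactones, Boc and ester are tolerated and no stereocentre is touched.

Step 13
Reactants: 19 (coupled furoate from step 12)
Product: 22 CNP0155196.1 (target), via ammonium furoic acid 20 (not isolated), via hydroxybutenolide 21 (not isolated)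
Conditions: TFA/CH2Cl2 (1:3), 0 °C → rt; evaporate; O2, methylene blue (2 mol %), white LED, MeCN, 0 °C; then aq NaHCO3 to pH 7–8, rt
Reagents that add atoms: dioxygen (as singlet oxygen), O=O
Why: Proposed new method: after acidolysis of Boc and the tert-butyl ester, singlet oxygen adds [4+2] across C2/C5 of the furoic acid and the endoperoxide fragments with loss of CO2 to the 5-hydroxybutenolide (carbonyl at the former carboxyl carbon, so the regiochemistry is fixed; the ammonium is inert to 1O2); on neutralisation the secondary amine condenses with the masked aldehyde C5 and the iminium is closed by the carboxylate to the seven-membered N,O-acetal, which equilibrates through that iminium to the epimer with C5–O antiperiplanar to the nitrogen lone pair (C5 S); the closest known reactions are the sensitised photooxygenation of 2-furoic acids to 5-hydroxy-2(5H)-furanones and the condensation of 5-hydroxybutenolides with secondary amines to 5-amino-2(5H)-furanones.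

**Compound list**

1 | 3-methylfuran-2(5H)-one | CC1=CCOC1=O | starting material
2 | 3-methyl-2-(triisopropylsilyloxy)furan | Cc1ccoc1O[Si](C(C)C)(C(C)C)C(C)C | intermediate
3 | 5-lithio-3-methyl-2-(triisopropylsilyloxy)furan (not isolated) | [Li]c1cc(C)c(O[Si](C(C)C)(C(C)C)C(C)C)o1 | intermediate
4 | 5-(2-bromoethyl)-3-methyl-2-(triisopropylsilyloxy)furan | Cc1cc(CCBr)oc1O[Si](C(C)C)(C(C)C)C(C)C | intermediate
5 | methyl (2S)-1-(tert-butoxycarbonyl)-5-oxopyrrolidine-2-carboxylate | COC(=O)[C@@H]1CCC(=O)N1C(=O)OC(C)(C)C | starting material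
6 | methyl (2S)-1-(tert-butoxycarbonyl)-5-hydroxypyrrolidine-2-carboxylate, C5 epimers (not isolated) | COC(=O)[C@@H]1CCC(O)N1C(=O)OC(C)(C)C | intermediate
7 | methyl (2S)-1-(tert-butoxycarbonyl)-5-methoxypyrrolidine-2-carboxylate, C5 epimers | COC(=O)[C@@H]1CCC(OC)N1C(=O)OC(C)(C)C | intermediate
8 | methyl (2S,5S)-1-(tert-butoxycarbonyl)-5-[(2S)-2-(2-bromoethyl)-4-methyl-5-oxo-2,5-dihydrofuran-2-yl]pyrrolidine-2-carboxylate | BrCC[C@]1(C=C(C)C(=O)O1)[C@@H]1CC[C@@H](C(=O)OC)N1C(=O)OC(C)(C)C | intermediate
9 | methyl (2S,5S)-1-(tert-butoxycarbonyl)-5-[(2R,4R)-2-(2-bromoethyl)-4-methyl-5-oxooxolan-2-yl]pyrrolidine-2-carboxylate | BrCC[C@]1(C[C@@H](C)C(=O)O1)[C@@H]1CC[C@@H](C(=O)OC)N1C(=O)OC(C)(C)C | intermediate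
10 | dilithium (2S,5S)-1-(tert-butoxycarbonyl)-5-[(3R,5R)-1-bromo-5-carboxylato-3-hydroxyhexan-3-yl]pyrrolidine-2-carboxylate (ring-opened, not isolated) | BrCC[C@](O)(C[C@@H](C)C(=O)[O-])[C@@H]1CC[C@@H](C(=O)[O-])N1C(=O)OC(C)(C)C.[Li+].[Li+] | intermediate
11 | (2S,5S)-1-(tert-butoxycarbonyl)-5-[(2R,4R)-2-(2-bromoethyl)-4-methyl-5-oxooxolan-2-yl]pyrrolidine-2-carboxylic acid | BrCC[C@]1(C[C@@H](C)C(=O)O1)[C@@H]1CC[C@@H](C(=O)O)N1C(=O)OC(C)(C)C | intermediate
12 | tert-butyl (2S)-5-acetoxy-2-[(2R,4R)-2-(2-bromoethyl)-4-methyl-5-oxooxolan-2-yl]pyrrolidine-1-carboxylate, acetoxy epimers (not isolated) | BrCC[C@]1(C[C@@H](C)C(=O)O1)[C@@H]1CCC(OC(C)=O)N1C(=O)OC(C)(C)C | intermediate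
13 | tert-butyl (2S,5S)-2-[(2R,4R)-2-(2-bromoethyl)-4-methyl-5-oxooxolan-2-yl]-5-[(2S)-4-methyl-5-oxo-2,5-dihydrofuran-2-yl]pyrrolidine-1-carboxylate | BrCC[C@]1(C[C@@H](C)C(=O)O1)[C@@H]1CC[C@@H]([C@@H]2C=C(C)C(=O)O2)N1C(=O)OC(C)(C)C | intermediate
14 | tert-butyl (2S,5S)-2-[(2R,4R)-2-(2-bromoethyl)-4-methyl-5-oxooxolan-2-yl]-5-[(2S,4S)-4-methyl-5-oxooxolan-2-yl]pyrrolidine-1-carboxylate | BrCC[C@]1(C[C@@H](C)C(=O)O1)[C@@H]1CC[C@@H]([C@@H]2C[C@H](C)C(=O)O2)N1C(=O)OC(C)(C)C | intermediate
15 | 3-methylfuran-2-carboxylic acid | Cc1ccoc1C(=O)O | starting material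
16 | 4,5-dibromo-3-methylfuran-2-carboxylic acid | Cc1c(Br)c(Br)oc1C(=O)O | intermediate
17 | 4-bromo-3-methylfuran-2-carboxylic acid | Cc1c(Br)coc1C(=O)O | intermediate
18 | tert-butyl 4-bromo-3-methylfuran-2-carboxylate | Cc1c(Br)coc1C(=O)OC(C)(C)C | intermediate
19 | tert-butyl (2S,5S)-2-[(2S,4R)-2-{2-[5-(tert-butoxycarbonyl)-4-methylfuran-3-yl]ethyl}-4-methyl-5-oxooxolan-2-yl]-5-[(2S,4S)-4-methyl-5-oxooxolan-2-yl]pyrrolidine-1-carboxylate | Cc1c(CC[C@]2(C[C@@H](C)C(=O)O2)[C@@H]2CC[C@@H]([C@@H]3C[C@H](C)C(=O)O3)N2C(=O)OC(C)(C)C)coc1C(=O)OC(C)(C)C | intermediate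
20 | 3-methyl-4-{2-[(2S,4R)-4-methyl-2-{(2S,5S)-5-[(2S,4S)-4-methyl-5-oxooxolan-2-yl]pyrrolidin-2-yl}-5-oxooxolan-2-yl]ethyl}furan-2-carboxylic acid, trifluoroacetate salt (not isolated) | Cc1c(CC[C@]2(C[C@@H](C)C(=O)O2)[C@@H]2CC[C@@H]([C@@H]3C[C@H](C)C(=O)O3)N2)coc1C(=O)O.OC(=O)C(F)(F)F | intermediate
21 | 5-hydroxy-3-methyl-4-{2-[(2S,4R)-4-methyl-2-{(2S,5S)-5-[(2S,4S)-4-methyl-5-oxooxolan-2-yl]pyrrolidin-2-yl}-5-oxooxolan-2-yl]ethyl}furan-2(5H)-one, trifluoroacetate salt, hemiacetal epimers (not isolated) | CC1=C(CC[C@]2(C[C@@H](C)C(=O)O2)[C@@H]2CC[C@@H]([C@@H]3C[C@H](C)C(=O)O3)N2)C(O)OC1=O.OC(=O)C(F)(F)F | intermediate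
22 | CNP0155196.1: pyrrolo[1,2-a]azepine with C5–C6-fused 3-methylbutenolide N,O-acetal (C5 S), C9 spiro-α-methyl-γ-lactone (C9 S, CHMe R, methyl trans to C9a), C9a S, and C3 (S)-[(2S,4S)-4-methyl-5-oxooxolan-2-yl] | CC1=C2CC[C@]3(C[C@@H](C)C(=O)O3)[C@@H]3CC[C@@H]([C@@H]4C[C@H](C)C(=O)O4)N3[C@H]2OC1=O | target

**Step count and risks**

Total steps: 13. Longest linear sequence: 9 (steps 1, 2, 4, 5, 6, 7, 8, 12, 13).

The three steps most likely to fail:

Step 13. The one-pot deprotection, photooxygenation and ring closure is untested on this system. The free amine could instead undergo O→N acyl transfer with a neighbouring lactone, or the C5 epimer ratio could be poor. The fallback moves the dearomatisation to the simple furoic acid. It sets out from 17: sensitised photooxygenation (O2, rose bengal, hν, MeOH) with loss of CO2 gives 4-bromo-5-hydroxy-3-methylfuran-2(5H)-one F2, which in the same pot with catalytic H2SO4 in refluxing methanol gives the pseudo-ester 4-bromo-5-methoxy-3-methylfuran-2(5H)-one F3. Nickel/zinc reductive coupling of this vinylogous acyl bromide with 14 (conditions of step 12) gives the Boc-protected methoxybutenolide F4. TFA/H2O at 40 °C removes Boc and hydrolyses the pseudo-ester, which brings the route back at 21; neutralisation then gives 22. Steps 11 and 12 are not needed in this variant.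

Step 5. Direction by the Boc carbonyl may be too weak for this hindered, electron-poor trisubstituted alkene, giving no conversion or the methyl epimer. The fallback replaces substrate direction by catalyst control on the ring-opened acid. It sets out from 8: LiOH (3 equiv, THF/H2O) opens the butenolide and saponifies the ester to dilithium (2S,5S)-1-(tert-butoxycarbonyl)-5-[(3S,4Z)-1-bromo-5-carboxylato-3-hydroxyhex-4-en-3-yl]pyrrolidine-2-carboxylate F1. This angelate-type carboxylate is hydrogenated with Ru(OAc)2[(R)-BINAP], H2 (50 atm), MeOH; the BINAP antipode is chosen by the tiglic acid precedent and checked against the other one. The route comes back at 10, which is acidified to 11 as in step 6.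

Step 7. The second vinylogous Mannich reaction may give the 2,5-cis pyrrolidine or poor threo selectivity on the N-Boc iminium ion.

**Further compounds**

F1 | step 5 | dilithium (2S,5S)-1-(tert-butoxycarbonyl)-5-[(3S,4Z)-1-bromo-5-carboxylato-3-hydroxyhex-4-en-3-yl]pyrrolidine-2-carboxylate | BrCC[C@](O)(/C=C(C)\C(=O)[O-])[C@@H]1CC[C@@H](C(=O)[O-])N1C(=O)OC(C)(C)C.[Li+].[Li+]
F2 | step 13 | 4-bromo-5-hydroxy-3-methylfuran-2(5H)-one (racemic) | CC1=C(Br)C(O)OC1=O
F3 | step 13 | 4-bromo-5-methoxy-3-methylfuran-2(5H)-one (racemic) | COC1OC(=O)C(C)=C1Br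
F4 | step 13 | tert-butyl (2S,5S)-2-[(2S,4R)-2-[2-(2-methoxy-4-methyl-5-oxo-2,5-dihydrofuran-3-yl)ethyl]-4-methyl-5-oxooxolan-2-yl]-5-[(2S,4S)-4-methyl-5-oxooxolan-2-yl]pyrrolidine-1-carboxylate (acetal epimers) | COC1OC(=O)C(C)=C1CC[C@]2(C[C@@H](C)C(=O)O2)[C@@H]2CC[C@@H]([C@@H]3C[C@H](C)C(=O)O3)N2C(=O)OC(C)(C)C
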